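**Retrosynthetic overview**
1. Target 16 ⇒ (global desilylation, saturation of C3=C4) ⇒ (S)-flav-3-ene 14 ⇒ cut C2–C1' ⇒ racemic 2-ethoxy-2H-chromene 6 + aryl boronate 12.
2. Enabling feature: C2 is bonded to ring oxygen O1. At the chromene level it is conjugated through C3=C4 with ring A and its 7-OMe, so loss of ethoxide turns rings A/C into a flat, aromatic 10π 1-benzopyrylium cation. Both enantiomers of 6 therefore converge. C1' of ring B lies ortho/para to its two oxygens and is the natural nucleophilic carbon.
3. 6 ⇒ osthole 1, which already holds rings A and C, the 7-OMe and all five side-chain carbons. Only an E-selective allylic oxidation and a lactone-to-acetal reduction are needed. 12 ⇒ 4-bromoresorcinol 7.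
4. Ring order: no ring is built. Rings A and C come with 1 and ring B with 7. Ring C is walked through the levels 2-pyranone → 2H-pyran acetal → pyrylium → 2H-pyran → dihydropyran.

Key step: step 8

Assumption: the sense of induction for this ortho-substituted boronate cannot be predicted with certainty. The catalyst can be made from L- or D-tartaric acid, and the antipode that delivers the aryl group to the C2 face giving (S) is used.

**Step 1**
Reactants: 1 osthole
Product: 2 (E)-4-(7-methoxy-2-oxo-2H-chromen-8-yl)-2-methylbut-2-enal
Conditions: SeO2 (1.2 equiv), 1,4-dioxane, trace H2O, 80 °C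
Reagents that add atoms: selenium dioxide, O=[Se]=O
Why: Riley-type SeO2 allylic oxidation (ene reaction, then [2,3]-sigmatropic shift) attacks the more substituted alkene terminus and only the methyl group trans to the benzylic chain, which fixes the E geometry, while the electron-poor coumarin C3=C4 bond is inert.

**Step 2**
Reactants: 2 (E)-enal
Product: 3 8-[(E)-4-hydroxy-3-methylbut-2-enyl]-7-methoxy-2H-chromen-2-one
Conditions: NaBH4, CeCl3·7H2O, MeOH, −20 to 0 °C
Reagents that add atoms: none
Why: Luche 1,2-reduction converts the enal into the allylic alcohol without touching the alkene geometry, and the much less electrophilic coumarin lactone should survive the short cold exposure.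

**Step 3**
Reactants: 3 allylic alcohol
Product: 4 8-[(E)-4-(tert-butyldiphenylsilyloxy)-3-methylbut-2-enyl]-7-methoxy-2H-chromen-2-one
Conditions: TBDPSCl, imidazole, DMF, 0 °C to rt
Reagents that add atoms: tert-butyldiphenylsilyl chloride, CC(C)(C)[Si](Cl)(c1ccccc1)c1ccccc1
Why: Standard silylation of a primary alcohol; TBDPS should withstand DIBAL-H, the acidic ethanol of step 4 and the Lewis acid of step 8, yet leaves with fluoride together with the aryl TBS groups.

**Step 4**
Reactants: 4 TBDPS-protected coumarin
Product: 6 rac-2-ethoxy-7-methoxy-8-[(E)-4-(tert-butyldiphenylsilyloxy)-3-methylbut-2-enyl]-2H-chromene, via 2H-chromen-2-ol 5 (not isolated)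
Conditions: DIBAL-H (1.1 equiv), CH2Cl2, −78 °C; Rochelle salt work-up; crude 5, abs. EtOH, PPTS (cat.), 3 Å MS, 0 °C to rt; Et3N quench; Et3N-deactivated silica
Reagents that add atoms: ethanol, CCO
Why: Partial DIBAL-H reduction of a coumarin stops at the aluminium lactolate at −78 °C, and the lactol is acetalised under acid catalysis through the 7-methoxy-stabilised benzopyrylium ion; the acetal centre is racemic on purpose because step 8 erases it.

**Step 5**
Reactants: 7 4-bromoresorcinol
Product: 8 1-bromo-2,4-bis(tert-butyldimethylsilyloxy)benzene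
Conditions: TBSCl (2.4 equiv), imidazole, DMF, rt
Reagents that add atoms: tert-butyldimethylsilyl chloride, CC(C)(C)[Si](C)(C)Cl
Why: Standard double silylation of phenols; aryl TBS ethers tolerate organolithium, mild acid and Lewis acid and are cleaved by fluoride at the end.

**Step 6**
Reactants: 8 bis(silyl) aryl bromide
Product: 11 2,4-bis(tert-butyldimethylsilyloxy)phenylboronic acid, via aryllithium 9 (not isolated), via lithium aryltriisopropoxyborate 10 (not isolated)
Conditions: B(Oi-Pr)3 (1.3 equiv), THF/toluene, −78 °C, n-BuLi (1.1 equiv) added slowly; to −20 °C; aq. HCl to pH 6, 0 °C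
Reagents that add atoms: triisopropyl borate, CC(C)OB(OC(C)C)OC(C)C; water, O
Why: Bromine–lithium exchange with in situ borate trapping should capture the aryllithium before the ortho O-to-C silyl shift (retro-Brook rearrangement) can occur, and mild hydrolysis gives the boronic acid.

**Step 7**
Reactants: 11 arylboronic acid
Product: 12 diethyl 2,4-bis(tert-butyldimethylsilyloxy)phenylboronate
Conditions: abs. EtOH, toluene, 3 Å MS, rt, then azeotropic evaporation; used crude
Reagents that add atoms: ethanol, CCO
Why: Reversible boronic acid esterification, driven by removal of water, gives the exchange-labile acyclic boronate that the catalyst of step 8 requires.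

**Step 8**
Reactants: 6 rac-2-ethoxy-2H-chromene; 12 diethyl arylboronate (1.5 equiv)
Product: 14 (S)-2-[2,4-bis(tert-butyldimethylsilyloxy)phenyl]-7-methoxy-8-[(E)-4-(tert-butyldiphenylsilyloxy)-3-methylbut-2-enyl]-2H-chromene, via benzopyrylium arylborate ion pair 13 (not isolated)
Conditions: tartaric acid monoamide (chiral 2,3-dihydroxy acid, 10 mol %), Yb(OTf)3 (9 mol %), EtOAc, −20 °C, dark; cold Et3N/aq. NaHCO3 quench
Reagents that add atoms: none
Why: The dihydroxy acid exchanges with the ethoxides of 12 to give a chiral, more Lewis acidic dioxaborolane, which together with the lanthanide triflate takes the ethoxide from either enantiomer of 6, so both collapse to the same planar aromatic 1-benzopyrylium cation paired with a chiral aryl borate (13, drawn with ethoxides in place of the catalyst diol). The aryl group then migrates from tetracoordinate boron through its ipso carbon to C2 inside the contact ion pair, forming the C2–C1' bond and releasing triethyl borate. The closest known reaction type is the chiral diol acid/lanthanide triflate catalysed enantioselective addition of aryl and alkenyl boronates to 2-alkoxy-2H-chromenes, a Petasis-like boronate addition to an oxocarbenium ion. No ring is closed, since rings A and C are carried over from 6 and ring B from 12. The only stereocentre, C2, is controlled by the chiral ligand on boron, which shields one face of the flat cation, so the racemic acetal is funnelled stereoconvergently into the (S) product. The step needs C2 over C4 attack, secured by the higher positive charge next to O1 and by the borate sitting where the ethoxide left, and ipso transfer over Friedel–Crafts attack, secured by the silyloxy groups ortho and para to boron, while the 7-OMe eases ionisation and the silyl ethers and trisubstituted alkene are spectators.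

**Step 9**
Reactants: 14 (S)-flav-3-ene
Product: 15 (S)-2-[2,4-bis(tert-butyldimethylsilyloxy)phenyl]-7-methoxy-8-[(E)-4-(tert-butyldiphenylsilyloxy)-3-methylbut-2-enyl]chroman
Conditions: 2-nitrobenzenesulfonohydrazide (NBSH, in portions), Et3N, CH2Cl2, rt, dark
Reagents that add atoms: none
Why: Diimide reduction (concerted syn H2 transfer) should be much faster at the cis-disubstituted ring alkene than at the trisubstituted side-chain alkene shielded by CH2OTBDPS, and being free of metal and acid it neither shifts the alkene towards C2 nor cleaves the benzylic C2–O bond, so C2 stays (S).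

**Step 10**
Reactants: 15 (S)-flavan tris(silyl ether)
Product: 16 morusyunnansin E
Conditions: TBAF (4 equiv), AcOH (4 equiv), THF, 0 °C to rt
Reagents that add atoms: none
Why: Fluoride-mediated cleavage removes all three silyl ethers in one operation, and the acetic acid buffer keeps the 4'-phenol protonated so that ring opening to a para-quinone methide, the path to C2 racemisation, is not entered.

**Compound list**
1 | osthole, 7-methoxy-8-(3-methylbut-2-enyl)-2H-chromen-2-one | COc1ccc2ccc(=O)oc2c1CC=C(C)C | starting material
2 | (E)-4-(7-methoxy-2-oxo-2H-chromen-8-yl)-2-methylbut-2-enal | COc1ccc2ccc(=O)oc2c1C/C=C(\C)C=O | intermediate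
3 | 8-[(E)-4-hydroxy-3-methylbut-2-enyl]-7-methoxy-2H-chromen-2-one | COc1ccc2ccc(=O)oc2c1C/C=C(\C)CO | intermediate
4 | TBDPS ether of 3 | COc1ccc2ccc(=O)oc2c1C/C=C(\C)CO[Si](c3ccccc3)(c4ccccc4)C(C)(C)C | intermediate
5 | rac-2H-chromen-2-ol (lactol of 4) | COc1ccc2c(c1C/C=C(\C)CO[Si](c3ccccc3)(c4ccccc4)C(C)(C)C)OC(O)C=C2 | intermediate
6 | rac-2-ethoxy-2H-chromene acetal | COc1ccc2c(c1C/C=C(\C)CO[Si](c3ccccc3)(c4ccccc4)C(C)(C)C)OC(OCC)C=C2 | intermediate
7 | 4-bromoresorcinol (4-bromobenzene-1,3-diol) | Oc1ccc(Br)c(O)c1 | starting material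
8 | 1-bromo-2,4-bis(tert-butyldimethylsilyloxy)benzene | CC(C)(C)[Si](C)(C)Oc1ccc(Br)c(O[Si](C)(C)C(C)(C)C)c1 | intermediate
9 | 2,4-bis(tert-butyldimethylsilyloxy)phenyllithium | [Li]c1ccc(O[Si](C)(C)C(C)(C)C)cc1O[Si](C)(C)C(C)(C)C | intermediate
10 | lithium [2,4-bis(tert-butyldimethylsilyloxy)phenyl]triisopropoxyborate | [Li+].CC(C)O[B-](OC(C)C)(OC(C)C)c1ccc(O[Si](C)(C)C(C)(C)C)cc1O[Si](C)(C)C(C)(C)C | intermediate
11 | 2,4-bis(tert-butyldimethylsilyloxy)phenylboronic acid | OB(O)c1ccc(O[Si](C)(C)C(C)(C)C)cc1O[Si](C)(C)C(C)(C)C | intermediate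
12 | diethyl 2,4-bis(tert-butyldimethylsilyloxy)phenylboronate | CCOB(OCC)c1ccc(O[Si](C)(C)C(C)(C)C)cc1O[Si](C)(C)C(C)(C)C | intermediate
13 | 1-benzopyrylium aryl(triethoxy)borate ion pair | COc1ccc2ccc[o+]c2c1C/C=C(\C)CO[Si](c3ccccc3)(c4ccccc4)C(C)(C)C.CCO[B-](OCC)(OCC)c1ccc(O[Si](C)(C)C(C)(C)C)cc1O[Si](C)(C)C(C)(C)C | intermediate
14 | (S)-2-aryl-2H-chromene (flav-3-ene) tris(silyl ether) | COc1ccc2c(c1C/C=C(\C)CO[Si](c3ccccc3)(c4ccccc4)C(C)(C)C)O[C@H](c1ccc(O[Si](C)(C)C(C)(C)C)cc1O[Si](C)(C)C(C)(C)C)C=C2 | intermediate
15 | (S)-flavan tris(silyl ether) | COc1ccc2c(c1C/C=C(\C)CO[Si](c3ccccc3)(c4ccccc4)C(C)(C)C)O[C@H](c1ccc(O[Si](C)(C)C(C)(C)C)cc1O[Si](C)(C)C(C)(C)C)CC2 | intermediate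
16 | morusyunnansin E, (2S)-2-(2,4-dihydroxyphenyl)-8-[(E)-4-hydroxy-3-methylbut-2-enyl]-7-methoxychroman | COc1ccc2c(c1C/C=C(\C)CO)O[C@H](c1ccc(O)cc1O)CC2 | target

**Total step count:** 10. **Longest linear sequence:** 7 (steps 1–4, 8–10).

**Steps most likely to fail**

**Step 8.**
- What may go wrong:
  - slow aryl transfer from the hindered ortho-silyloxy boronate;
  - poor facial selectivity in the ion pair;
  - hydride transfer from the product to the cation;
  - erosion of configuration by reversible Lewis acid ionisation of the product C2–O1 bond.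
- Fallback: the same bond is formed, but the stereocentre is set separately. It sets out from 4 and 8 and returns at 15.
- Coumarin 4 is reduced at C3=C4 by copper hydride conjugate reduction (Cu(OAc)2, 1,2-bis(diphenylphosphino)benzene, PMHS, t-BuOH, toluene) to the dihydrocoumarin F1.
- Aryllithium 9, made from 8 (n-BuLi, Et2O, −78 °C), opens the lactone of F1 to the hydroxyaryl propyl aryl ketone F2.
- Noyori asymmetric transfer hydrogenation (RuCl(p-cymene)[(R,R)-TsDPEN], HCO2H/Et3N) gives the (R)-benzylic alcohol F3.
- Intramolecular Mitsunobu etherification (PPh3, DIAD, THF, 0 °C) recloses ring C with inversion to give (S)-flavan 15, so step 9 is bypassed as well.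

**Step 9.**
- What may go wrong: the side-chain alkene may begin to be reduced before the ring alkene is consumed, or light-induced electrocyclic opening of the 2H-pyran ring may scramble C2.
- Fallback: it sets out from 14 and returns at 15, and replaces steric discrimination by electronic recognition.
- A ligated copper hydride (Cu(OAc)2, DTBM-SEGPHOS, (MeO)2MeSiH, i-PrOH, THF) hydrocuprates only the aryl-conjugated C3=C4 bond, placing copper at benzylic C4.
- The alcohol protonates the benzylcopper (copper-catalysed transfer hydrogenation of aryl alkenes). Unactivated trisubstituted alkenes do not insert.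
- This fallback makes no new compound (F0).

**Step 4.**
- What may go wrong:
  - over-reduction through the open hydroxycinnamaldehyde tautomer of the lactolate;
  - Z-to-E isomerisation of that tautomer;
  - loss of the labile acetal on silica.
- Fallback: reduce fully on purpose and return by oxidation. It sets out from 4 and returns at 5.
- Excess DIBAL-H (3 equiv, CH2Cl2, −78 to 0 °C) gives the (Z)-hydroxypropenyl phenol F4.
- MnO2 (CH2Cl2, rt) oxidises only the allylic alcohol, and the (Z)-enal closes at once to lactol 5, which is acetalised to 6 as before.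

**Further compounds**
F1 | step 8 | 8-[(E)-4-(tert-butyldiphenylsilyloxy)-3-methylbut-2-enyl]-7-methoxychroman-2-one | COc1ccc2c(c1C/C=C(\C)CO[Si](c3ccccc3)(c4ccccc4)C(C)(C)C)OC(=O)CC2
F2 | step 8 | 1-[2,4-bis(tert-butyldimethylsilyloxy)phenyl]-3-{2-hydroxy-4-methoxy-3-[(E)-4-(tert-butyldiphenylsilyloxy)-3-methylbut-2-enyl]phenyl}propan-1-one | COc1ccc(CCC(=O)c2ccc(O[Si](C)(C)C(C)(C)C)cc2O[Si](C)(C)C(C)(C)C)c(O)c1C/C=C(\C)CO[Si](c3ccccc3)(c4ccccc4)C(C)(C)C
F3 | step 8 | (R)-benzylic alcohol from F2 | COc1ccc(CC[C@@H](O)c2ccc(O[Si](C)(C)C(C)(C)C)cc2O[Si](C)(C)C(C)(C)C)c(O)c1C/C=C(\C)CO[Si](c3ccccc3)(c4ccccc4)C(C)(C)C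
F0 | step 9 | none | none
F4 | step 4 | 6-[(Z)-3-hydroxyprop-1-enyl]-3-methoxy-2-[(E)-4-(tert-butyldiphenylsilyloxy)-3-methylbut-2-enyl]phenol | COc1ccc(/C=C\CO)c(O)c1C/C=C(\C)CO[Si](c2ccccc2)(c3ccccc3)C(C)(C)C
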